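The target is numbered as a germacranolide: ring C1–C10, lactone O–C6/C7/C11/C12(=O) with exocyclic C13, ester carbon C14 on C10, methyl C15 on C4. Retrosynthetic cuts, in order: the C8 ester, C11=C13 (masked as CH2NMe2), C3–C4 (ring closure), C4=C5, then C7–C8 together with C11–C13, and C1=C10.
Enabling feature: C7 is the β-carbon of the butenolide ring O–C6–C7=C11–C12 and must bond to the acyl-level carbon C8, while C11 needs the extra carbon C13. A C8 dithiane anion and an iminium ion can therefore be added across C7=C11 in one flask, trans to the C6 side chain.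
Forward: the lactone ring is bought as the (S)-butenolide; acyclic fragment 2 (C8–C10, C1–C3, C14) is joined at C7 and C13 is added. C5 then becomes a Z-vinyl iodide and C3 an aldehyde, and a Nozaki–Hiyama–Kishi reaction closes the ten-membered ring at C3–C4. After that C8 goes from dithiane to ketone to alcohol to epoxyangelate, C14 to the methyl ester, and the amine to the methylene.
Stereochemistry: C6 comes from the butenolide, C7 from anti conjugate addition, C8 from hydride reduction next to C7, and C3 from the ring closure. The epoxide carbons come from a Sharpless epoxidation; C1=C10 from an E-selective Horner–Wadsworth–Emmons reaction and C4=C5 from a Z-selective iodo-Wittig reaction.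

Key step: step 7

Remarks:
- α/β refer to the usual germacranolide drawing (H7 α); the target is 3β-OH, 6βH, 7αH, 8β-acyloxy (3S,6R,7R,8R).
- C11 of the Mannich lactones is drawn as the expected 11βH isomer (aminomethyl trans to the C7 substituent); it becomes trigonal in step 22, so its configuration is not critical.
- 3-[(tert-Butyldimethylsilyl)oxy]propanal and methyl angelate are taken as purchasable. Triethyl phosphonoacetate is used because this ester carbon is reduced and only later re-oxidised to the methyl ester.

Step 1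
Reactants: 1 (S)-5-(hydroxymethyl)furan-2(5H)-one
Product: 2 (S)-5-[(trityloxy)methyl]furan-2(5H)-one
Conditions: Ph3CCl, pyridine, DMAP (cat.), CH2Cl2, rt
Reagents that add atoms: trityl chloride, ClC(c1ccccc1)(c1ccccc1)c1ccccc1
Why: Standard tritylation of a primary alcohol with a weak amine base that cannot enolise the butenolide, so C6 is untouched and the bulky ether later shields one face of the ring.

Step 2
Reactants: 3 triethyl phosphonoacetate; 4 bromoacetaldehyde diethyl acetal
Product: 6 ethyl 2-(diethoxyphosphoryl)-4,4-diethoxybutanoate, via sodium phosphonoacetate 5 (not isolated)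
Conditions: NaH, DMF, 0 °C to rt; then 4, NaI (cat.), 90 °C
Reagents that add atoms: none
Why: C-alkylation (SN2) of the stabilised phosphonoacetate carbanion with the primary bromide, helped by iodide exchange in warm DMF, is the usual route to α-substituted phosphonoacetates.

Step 3
Reactants: 6 ethyl 2-(diethoxyphosphoryl)-4,4-diethoxybutanoate
Product: 7 ethyl 2-(diethoxyphosphoryl)-3-(1,3-dithian-2-yl)propanoate
Conditions: HS(CH2)3SH, BF3·OEt2, CH2Cl2, 0 °C to rt
Reagents that add atoms: propane-1,3-dithiol, SCCCS
Why: Lewis-acid-catalysed transthioacetalisation exchanges the diethyl acetal for the more stable six-membered dithioacetal, and is placed here because no acid-labile silyl ether is yet present.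

Step 4
Reactants: 7 ethyl 2-(diethoxyphosphoryl)-3-(1,3-dithian-2-yl)propanoate; 8 3-[(tert-butyldimethylsilyl)oxy]propanal
Product: 10 ethyl (E)-5-[(tert-butyldimethylsilyl)oxy]-2-(1,3-dithian-2-ylmethyl)pent-2-enoate, via sodium phosphonate carbanion 9 (not isolated)
Conditions: NaH, THF, 0 °C; then 8, 0 °C to rt
Reagents that add atoms: none
Why: Horner–Wadsworth–Emmons olefination of an α-substituted phosphonoacetate with an unhindered aldehyde under equilibrating conditions should give mainly the E enoate (aldehyde chain trans to the ester, so C2 is cis to C9 as in the target), the minor Z isomer being removed by chromatography.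

Step 5
Reactants: 10 ethyl (E)-5-[(tert-butyldimethylsilyl)oxy]-2-(1,3-dithian-2-ylmethyl)pent-2-enoate
Product: 11 (E)-5-[(tert-butyldimethylsilyl)oxy]-2-(1,3-dithian-2-ylmethyl)pent-2-en-1-ol
Conditions: i-Bu2AlH, CH2Cl2, −78 °C; aq. potassium sodium tartrate
Reagents that add atoms: none
Why: 1,2-Reduction of the conjugated ester by i-Bu2AlH at low temperature gives the allylic alcohol without affecting the dithiane, the silyl ether or the alkene geometry, and removes the acidic γ-protons that would interfere with dithiane lithiation.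

Step 6
Reactants: 11 (E)-5-[(tert-butyldimethylsilyl)oxy]-2-(1,3-dithian-2-ylmethyl)pent-2-en-1-ol
Product: 12 fragment 2, 2-{(E)-2-[(tert-butyldiphenylsilyl)oxymethyl]-5-[(tert-butyldimethylsilyl)oxy]pent-2-enyl}-1,3-dithiane
Conditions: t-BuPh2SiCl, imidazole, DMF, rt
Reagents that add atoms: tert-butyl(chloro)diphenylsilane, CC(C)(C)[Si](Cl)(c1ccccc1)c1ccccc1
Why: Standard silylation gives the allylic TBDPS ether at C14, chosen because it outlasts the trityl ether at C5 and the TBS ether at C3 under acid, so the three primary oxygens can be freed in that order.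

Step 7
Reactants: 12 fragment 2 dithiane; 2 (S)-5-[(trityloxy)methyl]furan-2(5H)-one; 13 dimethylmethyleneiminium iodide
Product: 16 (3R,4S,5S)-3-[(dimethylamino)methyl]-4-{2-[(E)-2-[(tert-butyldiphenylsilyl)oxymethyl]-5-[(tert-butyldimethylsilyl)oxy]pent-2-enyl]-1,3-dithian-2-yl}-5-[(trityloxy)methyl]oxolan-2-one, via 2-lithiodithiane 14 (not isolated), via lithium lactone enolate 15 (not isolated)
Conditions: 12, n-BuLi, THF, −30 °C; DMPU, −78 °C; 2, −78 °C; then 13, −78 to 0 °C
Reagents that add atoms: none
Why: n-BuLi removes the dithiane C–H of 12 to give the sulfur-stabilised carbanion 14, which in the presence of DMPU adds in Michael fashion to C7 of butenolide 2 to give lithium enolate 15, and 15 is aminomethylated at C11 by the iminium ion of 13 (Mannich reaction). The closest known reaction type is the tandem conjugate addition of 2-lithio-1,3-dithianes to γ-substituted butenolides with enolate trapping, as used for trans-disubstituted lignan lactones, combined with the standard capture of lactone enolates by Eschenmoser's salt. No ring is closed: the two skeletal bonds C7–C8 and C11–C13 are formed and the lactone ring of 2 is kept. The new C7 stereocentre is controlled by C6, the carbanion entering the face anti to the trityloxymethyl group; the electrophile then enters C11 anti to the new C7 substituent, giving the trans,trans lactone. The step needs 1,4-addition to win over carbonyl addition and over deprotonation at C6, which the soft dithiane anion, the polar cosolvent and the low temperature should secure, and it needs C- rather than O-attack on the enolate, which the carbon-selective iminium electrophile secures.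

Step 8
Reactants: 16 trityl Mannich lactone
Product: 17 C5 alcohol, lactone 16 with free CH2OH in place of CH2OCPh3
Conditions: CF3CO2H, Et3SiH, CH2Cl2, −20 to 0 °C; aq. NaHCO3
Reagents that add atoms: none
Why: Acid ionises the trityl ether far faster than the primary TBS or TBDPS ethers and Et3SiH reduces the trityl cation irreversibly to triphenylmethane (ionic hydrogenolysis), the first equivalent of acid being absorbed by the amine.

Step 9
Reactants: 17 C5 alcohol
Product: 18 C5 aldehyde, lactone carrying CHO at C6
Conditions: (COCl)2, DMSO, CH2Cl2, −78 °C; Et3N, −78 to −40 °C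
Reagents that add atoms: none
Why: Swern oxidation tolerates the tertiary amine and the dithiane, and the low temperature limits epimerisation of the α-acyloxy aldehyde at C6, which is used crude.

Step 10
Reactants: 18 C5 aldehyde
Product: 19 Z-vinyl iodide, lactone carrying (Z)-CH=C(CH3)I at C6
Conditions: EtPPh3I, n-BuLi, THF, rt; I2, −78 °C; NaN(SiMe3)2, −20 °C; then 18, −78 to −20 °C
Reagents that add atoms: ethyltriphenylphosphonium iodide, CC[P+](c1ccccc1)(c1ccccc1)c1ccccc1.[I-]; iodine, [I][I]
Why: Stork–Zhao-type Wittig olefination with the α-iodoethylidene ylide proceeds through the kinetically favoured cis-oxaphosphetane and should give the Z-2-iodoalkene (iodine cis to C6), which fixes C3 cis to C6 across C4=C5 after the later coupling.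

Step 11
Reactants: 19 Z-vinyl iodide
Product: 20 C3 primary alcohol, 19 with the TBS ether cleaved
Conditions: HF·pyridine, pyridine, THF, 0 °C
Reagents that add atoms: none
Why: Under acidic fluoride a primary TBS ether is cleaved much faster than a primary TBDPS ether, so C3 is freed selectively while C14 stays protected.

Step 12
Reactants: 20 C3 primary alcohol
Product: 21 C3 aldehyde, β,γ-unsaturated aldehyde with vinyl iodide
Conditions: Dess–Martin periodinane, NaHCO3, CH2Cl2, 0 °C
Reagents that add atoms: none
Why: Dess–Martin oxidation buffered with bicarbonate gives the β,γ-unsaturated aldehyde without base-induced migration of C1=C10 into conjugation; the aldehyde is used at once.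

Step 13
Reactants: 21 C3 aldehyde
Product: 22 (11βH)-13-(dimethylamino)-3β-hydroxy-14-[(tert-butyldiphenylsilyl)oxy]-8,8-(propane-1,3-diyldithio)germacra-1(10)E,4Z-dien-12,6α-olide
Conditions: CrCl2 (excess), NiCl2 (cat.), DMSO/THF, rt, slow addition of 21 (high dilution)
Reagents that add atoms: none
Why: Nozaki–Hiyama–Kishi reaction, in which zerovalent nickel (formed from NiCl2 by CrCl2) inserts into the vinyl C–I bond and transmetalation gives a vinyl species of trivalent chromium that adds only to the aldehyde with retention of the Z geometry; the two cis alkenes, the trans-disposed lactone substituents and the quaternary C8 favour closure of the ten-membered ring, and C3 is set under macrocyclic control, addition with the aldehyde oxygen on the outer side of the forming ring being expected to favour the 3β (3S) alcohol.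

Step 14
Reactants: 22 macrocyclic C3 alcohol
Product: 23 C3 TBS ether of 22
Conditions: t-BuMe2SiOTf, 2,6-lutidine, CH2Cl2, −78 to 0 °C
Reagents that add atoms: tert-butyldimethylsilyl trifluoromethanesulfonate, CC(C)(C)[Si](C)(C)OS(=O)(=O)C(F)(F)F
Why: Silyl triflate silylation protects the hindered secondary allylic alcohol so that C8 can later be acylated and C14 oxidised without interference from C3.

Step 15
Reactants: 23 C3 TBS ether
Product: 25 8β-alcohol (H7 and H8 cis) with lactone 3-O-TBS 14-O-TBDPS and 13-NMe2 retained, via C8 ketone 24 (not isolated)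
Conditions: PhI(OCOCF3)2, CF3CO2H, MeCN/H2O, 0 °C; aq. NaHCO3, extraction; then NaBH4, CeCl3·7H2O, MeOH, −78 °C
Reagents that add atoms: water, O
Why: Oxidative dethioketalisation with [bis(trifluoroacetoxy)iodo]benzene (the amine shielded as its trifluoroacetate salt) unmasks the C8 ketone, which is prone to alkene migration and to β-elimination of the C6 carboxylate and is therefore reduced at once under Luche conditions; hydride is expected to attack C8 from the outer face syn to H7 and anti to the C7–C11 bond (Felkin–Anh-type 1,2-induction from C7), giving the 8β alcohol.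

Step 16
Reactants: 26 methyl angelate, methyl (Z)-2-methylbut-2-enoate
Product: 27 (Z)-2-methylbut-2-en-1-ol
Conditions: i-Bu2AlH, Et2O, −78 to 0 °C; aq. potassium sodium tartrate
Reagents that add atoms: none
Why: 1,2-Reduction of the enoate by i-Bu2AlH gives the allylic alcohol with the Z geometry retained.

Step 17
Reactants: 27 (Z)-2-methylbut-2-en-1-ol
Product: 28 (2S,3R)-(2,3-dimethyloxiran-2-yl)methanol
Conditions: Ti(Oi-Pr)4, L-(+)-diethyl tartrate, t-BuOOH, 4 Å molecular sieves, CH2Cl2, −20 °C
Reagents that add atoms: tert-butyl hydroperoxide, CC(C)(C)OO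
Why: Sharpless asymmetric epoxidation, in which L-(+)-tartrate delivers oxygen to the same face that turns geraniol into its (2S,3S) epoxide, here giving 2S,3R, while the Z alkene fixes the hydroxymethyl group and the C3 methyl cis on the oxirane.

Step 18
Reactants: 28 (2S,3R)-(2,3-dimethyloxiran-2-yl)methanol
Product: 29 (2R,3R)-2,3-dimethyloxirane-2-carboxylic acid
Conditions: RuCl3·xH2O (cat.), NaIO4, CCl4/MeCN/H2O, rt
Reagents that add atoms: water, O; sodium periodate (terminal oxidant, oxygen relayed through RuO4), [Na+].[O-]I(=O)(=O)=O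
Why: RuO4-catalysed oxidation converts the primary epoxy alcohol into the glycidic acid without opening the oxirane; the descriptor at C2 changes from S to R only because the substituent priorities change.

Step 19
Reactants: 25 8β-alcohol; 29 (2R,3R)-2,3-dimethyloxirane-2-carboxylic acid
Product: 31 8β-[(2R,3R)-2,3-dimethyloxirane-2-carbonyloxy] ester with lactone 3-O-TBS 14-O-TBDPS and 13-NMe2 retained, via Yamaguchi mixed anhydride 30 (not isolated)
Conditions: 29, 2,4,6-trichlorobenzoyl chloride, Et3N, toluene, rt; then 25, DMAP, rt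
Reagents that add atoms: none
Why: Yamaguchi esterification acylates the hindered secondary C8 alcohol through the mixed anhydride and DMAP, with retention at C8 and no epimerisable centre in the acid (its α-carbon is quaternary).

Step 20
Reactants: 31 8β-ester
Product: 32 C14 allylic alcohol, 31 with the TBDPS ether cleaved
Conditions: Bu4NF, AcOH, THF, 0 °C to rt
Reagents that add atoms: none
Why: Acetic-acid-buffered fluoride removes the unhindered primary TBDPS ether faster than the hindered secondary TBS ether at C3, and the buffering protects the lactone, the Mannich base and the epoxy ester from basic fluoride.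

Step 21
Reactants: 32 C14 allylic alcohol
Product: 34 C14 carboxylic acid (amino acid) with 3-O-TBS and 8β-ester retained, via C14 enal 33 (not isolated)
Conditions: MnO2, CH2Cl2, rt; filter; then NaClO2, NaH2PO4, 2-methyl-2-butene, t-BuOH/H2O, 0 °C to rt
Reagents that add atoms: sodium chlorite, [Na+].[O-]Cl=O
Why: MnO2 oxidises only the allylic primary alcohol (C3 is silylated), and Pinnick oxidation of the crude enal at about pH 4, where the amine is protonated and 2-methyl-2-butene traps HOCl, gives the acid without touching the alkenes, the epoxide or the E geometry.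

Step 22
Reactants: 34 C14 carboxylic acid
Product: 36 3-O-TBS ether of the target (methyl ester and α-methylene lactone in place), via trimethylammonium iodide 35 (not isolated)
Conditions: MeI (excess), KHCO3, DMF, rt
Reagents that add atoms: iodomethane, IC
Why: Iodomethane under bicarbonate buffering alkylates the carboxylate (ester formation) and quaternises the dimethylamino group, and the β-ammonium lactone then loses trimethylamine by E1cB (Hofmann-type) elimination, the standard release of an α-methylene lactone from its Mannich base.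

Step 23
Reactants: 36 3-O-TBS ether of the target
Product: 37 CNP0143679.1, methyl (1(10)E,4Z)-3β-hydroxy-8β-[(2R,3R)-2,3-dimethyloxirane-2-carbonyloxy]-6βH,7αH-germacra-1(10),4,11(13)-trien-12,6-olid-14-oate (3S,6R,7R,8R)
Conditions: HF·pyridine, pyridine, THF, 0 °C to rt
Reagents that add atoms: none
Why: Pyridine-buffered HF cleaves the secondary allylic TBS ether by standard fluoride desilylation under conditions that the glycidic ester, the enoate and the α-methylene lactone tolerate.

Compound list
1 | (S)-5-(hydroxymethyl)furan-2(5H)-one | O=C1O[C@@H](C=C1)CO | starting material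
2 | (S)-5-[(trityloxy)methyl]furan-2(5H)-one | O=C1O[C@@H](C=C1)COC(c2ccccc2)(c2ccccc2)c2ccccc2 | intermediate
3 | triethyl phosphonoacetate | CCOC(=O)CP(=O)(OCC)OCC | starting material
4 | bromoacetaldehyde diethyl acetal | CCOC(CBr)OCC | starting material
5 | sodium salt of triethyl phosphonoacetate | [Na+].CCOC(=O)[CH-]P(=O)(OCC)OCC | intermediate (not isolated)
6 | ethyl 2-(diethoxyphosphoryl)-4,4-diethoxybutanoate (racemic) | CCOC(=O)C(CC(OCC)OCC)P(=O)(OCC)OCC | intermediate
7 | ethyl 2-(diethoxyphosphoryl)-3-(1,3-dithian-2-yl)propanoate (racemic) | CCOC(=O)C(CC1SCCCS1)P(=O)(OCC)OCC | intermediate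
8 | 3-[(tert-butyldimethylsilyl)oxy]propanal | O=CCCO[Si](C)(C)C(C)(C)C | starting material
9 | sodium carbanion of phosphonate 7 | [Na+].CCOC(=O)[C-](CC1SCCCS1)P(=O)(OCC)OCC | intermediate (not isolated)
10 | ethyl (E)-5-[(tert-butyldimethylsilyl)oxy]-2-(1,3-dithian-2-ylmethyl)pent-2-enoate | CCOC(=O)/C(CC1SCCCS1)=C/CCO[Si](C)(C)C(C)(C)C | intermediate
11 | (E)-5-[(tert-butyldimethylsilyl)oxy]-2-(1,3-dithian-2-ylmethyl)pent-2-en-1-ol | OC/C(CC1SCCCS1)=C/CCO[Si](C)(C)C(C)(C)C | intermediate
12 | fragment 2, 2-{(E)-2-[(tert-butyldiphenylsilyl)oxymethyl]-5-[(tert-butyldimethylsilyl)oxy]pent-2-enyl}-1,3-dithiane | CC(C)(C)[Si](c1ccccc1)(c1ccccc1)OC/C(CC1SCCCS1)=C/CCO[Si](C)(C)C(C)(C)C | intermediate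
13 | dimethylmethyleneiminium iodide (Eschenmoser's salt) | C=[N+](C)C.[I-] | starting material
14 | 2-lithio derivative of fragment 2 | [Li]C1(SCCCS1)C/C(CO[Si](c2ccccc2)(c2ccccc2)C(C)(C)C)=C\CCO[Si](C)(C)C(C)(C)C | intermediate (not isolated)
15 | lithium enolate of the C7 adduct (C6/C7 trans) | C1=C(O[Li])O[C@H](COC(c2ccccc2)(c2ccccc2)c2ccccc2)[C@H]1C3(SCCCS3)C/C(CO[Si](c4ccccc4)(c4ccccc4)C(C)(C)C)=C\CCO[Si](C)(C)C(C)(C)C | intermediate (not isolated)
16 | (3R,4S,5S)-3-[(dimethylamino)methyl]-4-{2-[(E)-2-[(tert-butyldiphenylsilyl)oxymethyl]-5-[(tert-butyldimethylsilyl)oxy]pent-2-enyl]-1,3-dithian-2-yl}-5-[(trityloxy)methyl]oxolan-2-one | CN(C)C[C@@H]1C(=O)O[C@H](COC(c2ccccc2)(c2ccccc2)c2ccccc2)[C@H]1C3(SCCCS3)C/C(CO[Si](c4ccccc4)(c4ccccc4)C(C)(C)C)=C\CCO[Si](C)(C)C(C)(C)C | intermediate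
17 | C5 alcohol (16 with CH2OH at C6) | CN(C)C[C@@H]1C(=O)O[C@H](CO)[C@H]1C2(SCCCS2)C/C(CO[Si](c3ccccc3)(c3ccccc3)C(C)(C)C)=C\CCO[Si](C)(C)C(C)(C)C | intermediate
18 | C5 aldehyde (CHO at C6) | CN(C)C[C@@H]1C(=O)O[C@H](C=O)[C@H]1C2(SCCCS2)C/C(CO[Si](c3ccccc3)(c3ccccc3)C(C)(C)C)=C\CCO[Si](C)(C)C(C)(C)C | intermediate
19 | Z-vinyl iodide ((Z)-2-iodoprop-1-enyl at C6) | CN(C)C[C@@H]1C(=O)O[C@H](/C=C(/C)I)[C@H]1C2(SCCCS2)C/C(CO[Si](c3ccccc3)(c3ccccc3)C(C)(C)C)=C\CCO[Si](C)(C)C(C)(C)C | intermediate
20 | C3 primary alcohol (19 without TBS) | CN(C)C[C@@H]1C(=O)O[C@H](/C=C(/C)I)[C@H]1C2(SCCCS2)C/C(CO[Si](c3ccccc3)(c3ccccc3)C(C)(C)C)=C\CCO | intermediate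
21 | C3 aldehyde | CN(C)C[C@@H]1C(=O)O[C@H](/C=C(/C)I)[C@H]1C2(SCCCS2)C/C(CO[Si](c3ccccc3)(c3ccccc3)C(C)(C)C)=C\CC=O | intermediate
22 | (11βH)-13-(dimethylamino)-3β-hydroxy-14-[(tert-butyldiphenylsilyl)oxy]-8,8-(propane-1,3-diyldithio)germacra-1(10)E,4Z-dien-12,6α-olide | CN(C)C[C@@H]1C(=O)O[C@@H]2/C=C(/C)[C@@H](O)C/C=C(/CO[Si](c3ccccc3)(c3ccccc3)C(C)(C)C)CC4(SCCCS4)[C@@H]12 | intermediate
23 | 3-O-TBS ether of 22 | CN(C)C[C@@H]1C(=O)O[C@@H]2/C=C(/C)[C@@H](O[Si](C)(C)C(C)(C)C)C/C=C(/CO[Si](c3ccccc3)(c3ccccc3)C(C)(C)C)CC4(SCCCS4)[C@@H]12 | intermediate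
24 | C8 ketone | CN(C)C[C@@H]1C(=O)O[C@@H]2/C=C(/C)[C@@H](O[Si](C)(C)C(C)(C)C)C/C=C(/CO[Si](c3ccccc3)(c3ccccc3)C(C)(C)C)CC(=O)[C@@H]12 | intermediate (not isolated)
25 | 8β-alcohol | CN(C)C[C@@H]1C(=O)O[C@@H]2/C=C(/C)[C@@H](O[Si](C)(C)C(C)(C)C)C/C=C(/CO[Si](c3ccccc3)(c3ccccc3)C(C)(C)C)C[C@@H](O)[C@@H]12 | intermediate
26 | methyl angelate, methyl (Z)-2-methylbut-2-enoate | C/C=C(/C)C(=O)OC | starting material
27 | (Z)-2-methylbut-2-en-1-ol | C/C=C(/C)CO | intermediate
28 | (2S,3R)-(2,3-dimethyloxiran-2-yl)methanol | OC[C@]1(C)O[C@@H]1C | intermediate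
29 | (2R,3R)-2,3-dimethyloxirane-2-carboxylic acid | OC(=O)[C@]1(C)O[C@@H]1C | intermediate
30 | (2R,3R)-2,3-dimethyloxirane-2-carboxylic 2,4,6-trichlorobenzoic anhydride | O=C(OC(=O)[C@]1(C)O[C@@H]1C)c1c(Cl)cc(Cl)cc1Cl | intermediate (not isolated)
31 | 8β-epoxyangelate ester (3-O-TBS, 14-O-TBDPS, 13-NMe2) | CN(C)C[C@@H]1C(=O)O[C@@H]2/C=C(/C)[C@@H](O[Si](C)(C)C(C)(C)C)C/C=C(/CO[Si](c3ccccc3)(c3ccccc3)C(C)(C)C)C[C@@H](OC(=O)[C@]4(C)O[C@@H]4C)[C@@H]12 | intermediate
32 | C14 allylic alcohol | CN(C)C[C@@H]1C(=O)O[C@@H]2/C=C(/C)[C@@H](O[Si](C)(C)C(C)(C)C)C/C=C(/CO)C[C@@H](OC(=O)[C@]3(C)O[C@@H]3C)[C@@H]12 | intermediate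
33 | C14 enal | CN(C)C[C@@H]1C(=O)O[C@@H]2/C=C(/C)[C@@H](O[Si](C)(C)C(C)(C)C)C/C=C(/C=O)C[C@@H](OC(=O)[C@]3(C)O[C@@H]3C)[C@@H]12 | intermediate (not isolated)
34 | C14 carboxylic acid | CN(C)C[C@@H]1C(=O)O[C@@H]2/C=C(/C)[C@@H](O[Si](C)(C)C(C)(C)C)C/C=C(/C(=O)O)C[C@@H](OC(=O)[C@]3(C)O[C@@H]3C)[C@@H]12 | intermediate
35 | 13-trimethylammonium iodide of the C14 methyl ester | C[N+](C)(C)C[C@@H]1C(=O)O[C@@H]2/C=C(/C)[C@@H](O[Si](C)(C)C(C)(C)C)C/C=C(/C(=O)OC)C[C@@H](OC(=O)[C@]3(C)O[C@@H]3C)[C@@H]12.[I-] | intermediate (not isolated)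
36 | 3-O-TBS ether of the target | C=C1C(=O)O[C@@H]2/C=C(/C)[C@@H](O[Si](C)(C)C(C)(C)C)C/C=C(/C(=O)OC)C[C@@H](OC(=O)[C@]3(C)O[C@@H]3C)[C@@H]12 | intermediate
37 | CNP0143679.1 | C=C1C(=O)O[C@@H]2/C=C(/C)[C@@H](O)C/C=C(/C(=O)OC)C[C@@H](OC(=O)[C@]3(C)O[C@@H]3C)[C@@H]12 | target

Total step count: 23. Longest linear sequence: 19 steps (steps 2–15, then 19–23).

Steps most likely to fail

Step 7. The hindered tertiary carbanion may remove the C6 proton of the butenolide or attack the lactone carbonyl instead of C7, and the enolate may be captured only partly by the sparingly soluble iminium salt. Fallback, setting out from 12 and 2 and returning at 16: carbanion 14 is generated as before and quenched with CO2 to give the dithiane carboxylic acid F1. Its carboxylate is oxidised under visible-light photoredox catalysis ([Ir(dF(CF3)ppy)2(dtbbpy)]PF6, K2HPO4, DMF, blue light) to the neutral dithianyl radical, which adds to C7 of 2 anti to the trityloxymethyl group (decarboxylative Giese addition) and gives the C13-free lactone F2. F2 is then enolised with LiN(i-Pr)2 at −78 °C and aminomethylated with 13 to give 16. This replaces the basic carbanion by a radical and separates the two bond formations.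

Step 13. Intermolecular coupling or loss of iodine may compete with the slow ten-membered ring closure, and the addition to the C3 aldehyde may show low facial selectivity. Fallback, setting out from 22 as obtained (whatever its composition at C3) and returning at 22: Dess–Martin oxidation gives the C3 enone F3, and Corey–Bakshi–Shibata reduction with (R)-2-methyl-CBS-oxazaborolidine and catecholborane (alkenyl arm as the large group) sets the 3S alcohol under reagent control instead of ring control.

Step 15. Hydride may be delivered to the wrong face of C8, and the ketone may suffer alkene migration or β-elimination before it is reduced. Fallback, setting out from ketone 24 and returning at 31: the reduction is run for the face the substrate prefers to give the 8α alcohol F4, and F4 is esterified with acid 29 under Mitsunobu conditions (PPh3, DIAD, toluene, 0 °C to rt) with inversion at C8. This gives 31 directly and replaces step 19.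

Further compounds
F1 | step 7 | 2-{(E)-2-[(tert-butyldiphenylsilyl)oxymethyl]-5-[(tert-butyldimethylsilyl)oxy]pent-2-enyl}-1,3-dithiane-2-carboxylic acid | OC(=O)C1(SCCCS1)C/C(CO[Si](c2ccccc2)(c2ccccc2)C(C)(C)C)=C\CCO[Si](C)(C)C(C)(C)C
F2 | step 7 | (4S,5S)-4-(2-substituted 1,3-dithian-2-yl)-5-[(trityloxy)methyl]oxolan-2-one (16 without the aminomethyl group) | C1C(=O)O[C@H](COC(c2ccccc2)(c2ccccc2)c2ccccc2)[C@H]1C3(SCCCS3)C/C(CO[Si](c4ccccc4)(c4ccccc4)C(C)(C)C)=C\CCO[Si](C)(C)C(C)(C)C
F3 | step 13 | C3 enone of macrocycle 22 | CN(C)C[C@@H]1C(=O)O[C@@H]2/C=C(/C)C(=O)C/C=C(/CO[Si](c3ccccc3)(c3ccccc3)C(C)(C)C)CC4(SCCCS4)[C@@H]12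
F4 | step 15 | 8α-alcohol (C8 epimer of 25) | CN(C)C[C@@H]1C(=O)O[C@@H]2/C=C(/C)[C@@H](O[Si](C)(C)C(C)(C)C)C/C=C(/CO[Si](c3ccccc3)(c3ccccc3)C(C)(C)C)C[C@H](O)[C@@H]12
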